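The readings come from a simulation from invented constants, noise included.

The vessel was closed and stirred at constant volume, so whatever left G had to stand somewhere in the flask. That was my starting point when you asked for a quick number and suspected that birch, with its heavier J, would use up G faster.

| setting | noon | summer | autumn | ash | birch |
|---|---|---|---|---|---|
| G | 0.37 M | 0.37 M | 0.37 M | 0.37 M | 0.37 M |
| J | 0.38 M | 0.53 M | 0.95 M | 0.330 M | 1.00 M |
| remark | run made earlier | run made earlier | run made earlier |  |  |
| time |  |  |  | 8.0 h | 8.0 h |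

| run | time / h | Q / % | E / % | X / % | Z / % | G / % |
|---|---|---|---|---|---|---|
| noon | 1.00 | 1 | 2 | 14 | 6 | 81 |
| noon | 2.50 | 0 | 3 | 25 | 6 | 65 |
| noon | 3.00 | 0 | 5 | 27 | 13 | 59 |
| noon | 5.00 | 1 | 9 | 22 | 12 | 47 |
| noon | 6.00 | 5 | 14 | 25 | 11 | 41 |
| summer | 1.00 | 1 | 2 | 14 | 5 | 81 |
| summer | 2.50 | 2 | 3 | 24 | 8 | 63 |
| summer | 3.00 | 2 | 5 | 21 | 8 | 60 |
| summer | 5.00 | 3 | 7 | 25 | 9 | 49 |
| summer | 6.00 | 7 | 14 | 22 | 12 | 43 |
| autumn | 0.417 | 0 | 2 | 6 | 3 | 93 |
| autumn | 0.833 | 2 | 0 | 14 | 0 | 87 |
| autumn | 1.50 | 0 | 2 | 18 | 4 | 76 |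
| autumn | 3.00 | 3 | 5 | 25 | 7 | 60 |
| autumn | 6.00 | 8 | 12 | 23 | 9 | 42 |

(each reading ± 1.5 percentage points)

- which of these there is most of at the end, counted by the G in it, ash (E / Z / Q / G / X)
- which of these there is most of at the end, counted by the G in it, birch (E / Z / Q / G / X)
- final amount of the leader among these, as a percentage of the G charged, in ash
- final amount of the leader among these, as a percentage of the G charged, in birch

The readings did not bear that out. At 6.00 h G stood at 41% in noon and 42% in autumn, a gap inside the scatter of 1.5 percentage points, though autumn's J was 2.50 times noon's. So I reckoned one number for ash and birch alike.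

Early on X rose out of G; later the readings of X stopped climbing while G kept falling. I therefore treated G and X as one exchanging pair, a pre-equilibrium pool, and followed cG + cX. Averaged over the runs, it fell from 84.0% at 3.00 h to 65.3% at 6.00 h. Read off these scattered averages, that gave the pair's loss constant, the first-order rate at which G and X together leak to the other species: 0.0838 h⁻¹. G held 64.3% of the pair at the last readings, and I kept that share.

Carried to 8.0 h, my estimate of the pair came to 55.3% and of G to 35.5%. E, read at 14% in noon at 6.00 h, stayed below that estimate of G even with the pair's further loss added to it.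

The forecast named G for ash and G for birch, at 34% and 34%, lower than my figure: “G should still lead in both cases”. The flasks gave G in ash at 36.3% and G in birch at 36.3%.

    E ⇌ L (K = 0.620, k = 0.0410 h⁻¹)
    G ⇌ X (K = 0.660, k = 0.190 h⁻¹)
    J + Z → Q (k = 0.250 M⁻¹ h⁻¹)
    G → Z (k = 0.0570 h⁻¹)
    Z ⇌ L (K = 0.440, k = 0.250 h⁻¹)
    X → E (k = 0.100 h⁻¹)

In birch at 8.0 h the pair held 57.5%, against my 55.3%. I ran the same reckoning on the neighbouring flask, birch read at 20 h: 0.0838 h⁻¹ gave a pair of 20.2% and G of 13.0%. That flask held G at 14.9% and X at 9.00%, a pair of 23.9%, above my figure. Its leader was no longer G but Q, at 37.4%.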